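The readings were computed on assumed constants; noise was put on by code.

In both earlier runs one quantity holds steady within the scatter: the climb per minute of the reciprocal of f, where f is the fraction of the charged E left.

| flask | E | J | Q | remark | time |
|---|---|---|---|---|---|
| summer | 0.63 M | 2 equiv | 1.8 equiv | run made earlier |  |
| midnight | 0.63 M | 2 equiv | 2.7 equiv | run made earlier |  |
| Monday's | 0.63 M | 2.00 equiv | 2.00 equiv |  | 1.5 h |
| Friday's | 0.63 M | 2.00 equiv | 2.60 equiv |  | 1.5 h |
| Sunday's | 0.63 M | 2.00 equiv | 3.40 equiv |  | 1.5 h |

| run | time / min | E / % | Z / % |
|---|---|---|---|
| summer | 5.00 | 76 | 20 |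
| summer | 8.00 | 63 | 26 |
| summer | 12.0 | 56 | 29 |
| summer | 20.0 | 45 | 40 |
| summer | 25.0 | 36 | 43 |
| summer | 40.0 | 29 | 51 |
| summer | 60.0 | 21 | 56 |
| midnight | 5.00 | 77 | 19 |
| midnight | 8.00 | 67 | 23 |
| midnight | 12.0 | 55 | 30 |
| midnight | 20.0 | 46 | 39 |
| midnight | 25.0 | 40 | 43 |
| midnight | 40.0 | 27 | 52 |
| midnight | 60.0 | 21 | 57 |

(scatter of a reading: 1.5 percentage points)

- the numbers in the tables scatter with a standard deviation of 1.5 percentage points

- part of the E that has reacted at the end, Monday's
- part of the E that has reacted at the end, Friday's
- part of the E that has reacted at the end, Sunday's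
- what raising the equivalents of Q from its lowest to its highest value here does to the part of the E that has reacted (changes below 5 percentage points count as none) (it rises / no change / it falls)

The reciprocal starts at one, so the mean of the last readings of the two runs gives a climb s of 0.0627 /min, the reciprocal climb, and the readings at 8.00 min give 0.0673 /min. The objection is that J stands at 2.00 equiv, and a line of this kind is not what one J lost per E predicts. But that picture, tried on the summer run, needs a constant that sinks from 0.0322 /min to 0.0176 /min, so it is dropped. A second-order line of this kind is what follows if two J go per E, so that E and J fall together as fractions of their charges, and J at the end of a run can show this.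

The last readings already stand close to the answer, so the reckoning is a correction to them. Carried to 1.5 h, s is reckoned to lower f below the mean last reading by 5.9 points, which gives 84.9% reacted on Monday's. The objection here is scatter, but the mean reading carries 1.1 points, less than the correction.

Q raises a second doubt. The runs at 1.8 equiv and 2.7 equiv both end at 21% and 21%, yet two such readings can hide a gap of 2.1 points. Stretched in proportion over the Q asked about, that gap becomes 3.3 points, less than 5 points. On repeating the run, the reading to watch is E at 60.0 min, where the summer run stood at 21%.

The forecast gives 85% (82% to 88%) for Monday's, 85% (82% to 88%) for Friday's and 85% (80% to 89%) for Sunday's, with the trend no change: “nothing suggests a change”.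

The flasks give 84.5%, 84.5% and 84.5% reacted, and the trend is no change, a change of 0.052 points.

    G + Q ⇌ D (K = 2.23 /M, k = 0.0348 /M/s)
    J + G ⇌ L, settled at all times (K = 2370 /M)
    Z ⇌ X (K = 0.390, k = 0.00310 /s)
    E + J ⇌ G + Z (K = 0.560, k = 8.01 × 10⁻⁴ /M/s)

Monday's holds E at 15.5% and J at 15.9% of their charges at 1.50 h. A neighbouring flask, like Monday's but charged with 0.38 M of E, with the equivalents and the time held, is given s in proportion to its charge of E, 0.0378 /min, so f at the end is reckoned at 22.7%. That flask ends with 76.7% of its E reacted, E at 23% and J at 24% of their charges.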